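**Retrosynthetic overview** (tocopherol numbering: O1, C2–C4, C4a, C5–C8, C8a; chain C1'–C13')
- Feature: C2 of the benzopyran is a fully substituted carbon bearing O1, a methyl, C3 and chain carbon C1'. With a temporary carbonyl at C4 it becomes the β-carbon of a 2-methylchromone (4-pyranone ring fused to the arene).
- Key disconnection C2–C1': copper-catalysed enantioselective 1,4-addition of the C16 Grignard reagent to the 6-silyloxy-2,5,7,8-tetramethylchromone sets C2. The C4 carbonyl is then removed (reduction, ionic deoxygenation) and the phenol freed.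
- Chain: two copper-catalysed sp3–sp3 couplings. C9'–C10' joins the bought isopropenyl piece to the (S)-3-bromo-2-methylpropanol unit (C8'). C6'–C7' joins that to ozonolysed (S)-citronellyl bromide (C4').
- Ring order: the arene is bought (trimethylhydroquinone); the pyranone ring is closed in step 3; no ring is formed after that.

Key step: step 15

Assumption 1: (S)-citronellyl bromide is taken as purchased; it is otherwise one Appel step from (S)-citronellol.
Assumption 2: the sense of induction of the ferrocenyl diphosphine on a 2-methylchromone cannot be predicted with certainty. The (R,Sp) ligand is written; its mirror image would be used if a pilot run shows the 2S epimer is favoured.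
Remark: C8' is S by the CIP rules only because the terminal alkene raises the priority of the C9' branch; the spatial arrangement is that of 8'R in α-tocopherol.

Step 1
Reactants: 1 trimethylhydroquinone (2,3,5-trimethylbenzene-1,4-diol)
Product: 2 1-(2,5-dihydroxy-3,4,6-trimethylphenyl)ethanone
Conditions: AcOH, BF3·OEt2, 100 °C; then H2O, 80 °C
Reagents that add atoms: acetic acid, CC(=O)O
Why: Friedel–Crafts/Fries-type C-acetylation takes place at the only unsubstituted ring carbon of the electron-rich hydroquinone, ortho to a hydroxyl that then chelates the ketone.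

Step 2
Reactants: 2 1-(2,5-dihydroxy-3,4,6-trimethylphenyl)ethanone
Product: 3 1-(2,5-dihydroxy-3,4,6-trimethylphenyl)butane-1,3-dione
Conditions: NaH (5 equiv), EtOAc (excess), THF, reflux, argon; then cold 1 M HCl
Reagents that add atoms: ethyl acetate, CCOC(C)=O
Why: Crossed Claisen condensation of the methyl ketone enolate (both phenols held as sodium phenoxides) with ethyl acetate should give the β-diketone, the classical entry to 2-methylchromones from ortho-hydroxyacetophenones.

Step 3
Reactants: 3 1-(2,5-dihydroxy-3,4,6-trimethylphenyl)butane-1,3-dione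
Product: 4 6-hydroxy-2,5,7,8-tetramethyl-4H-chromen-4-one
Conditions: conc. HCl (cat.), EtOH, reflux
Reagents that add atoms: none
Why: Acid-catalysed cyclodehydration, in which the ortho phenol adds to the distal ketone and water is lost, closes the 4-pyranone ring onto the arene and also cleaves any aryl acetate formed in step 2.

Step 4
Reactants: 4 6-hydroxy-2,5,7,8-tetramethyl-4H-chromen-4-one
Product: 5 6-(tert-butyldimethylsilyloxy)-2,5,7,8-tetramethyl-4H-chromen-4-one
Conditions: TBSCl, imidazole, DMF, 40 °C
Reagents that add atoms: tert-butyldimethylsilyl chloride, CC(C)(C)[Si](C)(C)Cl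
Why: Silylation of the single phenol, flanked by two methyls as in the tocopherols, gives an ether that should survive Grignard reagent, Lewis acid and hydride and leave with fluoride.

Step 5
Reactants: 6 (S)-3-bromo-2-methylpropan-1-ol
Product: 7 (S)-(3-bromo-2-methylpropoxy)(tert-butyl)dimethylsilane
Conditions: TBSCl, imidazole, CH2Cl2, 0 °C to rt
Reagents that add atoms: tert-butyldimethylsilyl chloride, CC(C)(C)[Si](C)(C)Cl
Why: Standard silyl protection of the primary alcohol masks the acidic proton before the Grignard coupling and leaves the stereocentre untouched.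

Step 6
Reactants: 7 (S)-(3-bromo-2-methylpropoxy)(tert-butyl)dimethylsilane; 8 4-bromo-2-methylbut-1-ene
Product: 10 (R)-tert-butyl(2,6-dimethylhept-6-enyloxy)dimethylsilane, via 3-methylbut-3-enylmagnesium bromide 9 (not isolated)
Conditions: 8, Mg, THF, 40 °C; then 7, Li2CuCl4 (3 mol %), N-methylpyrrolidone (4 equiv), THF, 0 °C to rt
Reagents that add atoms: none
Why: Copper-catalysed cross-coupling of a primary alkyl Grignard reagent with a primary alkyl bromide forms C9'–C10' at a carbon next to the stereocentre, so the future C8' keeps its arrangement (only its descriptor changes from S to R).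

Step 7
Reactants: 10 (R)-tert-butyl(2,6-dimethylhept-6-enyloxy)dimethylsilane
Product: 11 (R)-2,6-dimethylhept-6-en-1-ol
Conditions: Bu4NF, THF, rt; then H2O
Reagents that add atoms: none
Why: Fluoride-driven desilylation of a primary silyl ether is neutral towards the 1,1-disubstituted alkene.

Step 8
Reactants: 11 (R)-2,6-dimethylhept-6-en-1-ol
Product: 12 (R)-7-bromo-2,6-dimethylhept-1-ene
Conditions: CBr4, PPh3, CH2Cl2, 0 °C
Reagents that add atoms: carbon tetrabromide, BrC(Br)(Br)Br
Why: The Appel reaction converts the primary alcohol into the bromide under neutral conditions that neither add to nor isomerise the isopropenyl group.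

Step 9
Reactants: 13 (S)-citronellyl bromide ((S)-8-bromo-2,6-dimethyloct-2-ene)
Product: 15 (S)-6-bromo-4-methylhexan-1-ol, via (S)-6-bromo-4-methylhexanal 14 (not isolated)
Conditions: O3, CH2Cl2/MeOH, −78 °C; then NaBH4, −78 to 0 °C
Reagents that add atoms: ozone, [O-][O+]=O
Why: Ozonolysis of the trisubstituted alkene with reductive work-up unveils the future C1' as a primary alcohol, while the primary bromide (future C6') and the stereocentre (future C4') are not affected.

Step 10
Reactants: 15 (S)-6-bromo-4-methylhexan-1-ol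
Product: 16 (S)-(6-bromo-4-methylhexyloxy)(tert-butyl)dimethylsilane
Conditions: TBSCl, imidazole, CH2Cl2, 0 °C to rt
Reagents that add atoms: tert-butyldimethylsilyl chloride, CC(C)(C)[Si](C)(C)Cl
Why: Silyl protection removes the acidic proton so that only the bromide end reacts in the next coupling.

Step 11
Reactants: 12 (R)-7-bromo-2,6-dimethylhept-1-ene; 16 (S)-(6-bromo-4-methylhexyloxy)(tert-butyl)dimethylsilane
Product: 18 tert-butyldimethyl[(4R,8S)-4,8,12-trimethyltridec-12-enyloxy]silane, via (R)-2,6-dimethylhept-6-enylmagnesium bromide 17 (not isolated)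
Conditions: 12, Mg, THF, 45 °C; then 16, Li2CuCl4 (3 mol %), N-methylpyrrolidone (4 equiv), THF, 0 °C to rt
Reagents that add atoms: none
Why: A second copper-catalysed Grignard–alkyl bromide cross-coupling forms C6'–C7' at an unhindered primary bromide and assembles the full C16 skeleton with both stereocentres carried in from the building blocks.

Step 12
Reactants: 18 tert-butyldimethyl[(4R,8S)-4,8,12-trimethyltridec-12-enyloxy]silane
Product: 19 (4R,8S)-4,8,12-trimethyltridec-12-en-1-ol
Conditions: Bu4NF, THF, rt; then H2O
Reagents that add atoms: none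
Why: Fluoride desilylation frees the C1' alcohol without touching the alkene.

Step 13
Reactants: 19 (4R,8S)-4,8,12-trimethyltridec-12-en-1-ol
Product: 20 (6S,10R)-13-bromo-2,6,10-trimethyltridec-1-ene
Conditions: CBr4, PPh3, CH2Cl2, 0 °C
Reagents that add atoms: carbon tetrabromide, BrC(Br)(Br)Br
Why: The Appel reaction gives the primary bromide under neutral conditions compatible with the terminal alkene.

Step 14
Reactants: 20 (6S,10R)-13-bromo-2,6,10-trimethyltridec-1-ene
Product: 21 (4R,8S)-4,8,12-trimethyltridec-12-enylmagnesium bromide (titrated solution in Et2O, used as such)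
Conditions: Mg turnings (activated with a trace of 1,2-dibromoethane), Et2O, reflux
Reagents that add atoms: magnesium, [Mg]
Why: Grignard formation by insertion of magnesium into the primary C–Br bond, run in diethyl ether because the copper step needs a weakly coordinating medium, leaves the remote alkene and both stereocentres untouched.

Step 15
Reactants: 5 6-(tert-butyldimethylsilyloxy)-2,5,7,8-tetramethyl-4H-chromen-4-one; 21 (4R,8S)-4,8,12-trimethyltridec-12-enylmagnesium bromide
Product: 24 (R)-6-(tert-butyldimethylsilyloxy)-2,5,7,8-tetramethyl-2-[(4R,8S)-4,8,12-trimethyltridec-12-enyl]chroman-4-one, via 4-silyloxybenzopyrylium triflate 22 (not isolated), via trimethylsilyl enol ether 23 (not isolated)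
Conditions: CuBr·SMe2 (5 mol %), (R)-1-[(Sp)-2-(dicyclohexylphosphino)ferrocenyl]ethyldiphenylphosphine (6 mol %), Me3SiOTf (1.5 equiv), CH2Cl2, −78 °C, 21 (1.5 equiv in Et2O) added over 3 h; then 1 M HCl, THF, 0 °C
Reagents that add atoms: none
Why: Proposed new method: Me3SiOTf silylates the C4 carbonyl of 5 to the benzopyrylium salt 22, whose C2 should be electrophilic enough to take an alkyl group although it already bears a methyl; the monovalent copper alkyl generated from 21 and the CuBr–diphosphine complex binds the C2–C3 bond, adds to C2 through a trivalent copper species and reductively eliminates to forge C2–C1', leaving silyl enol ether 23, which dilute acid hydrolyses to ketone 24. The closest known reaction types are the copper–ferrocenyl diphosphine catalysed enantioselective 1,4-addition of Grignard reagents to chromones that lack a C2 substituent, its silyl triflate or boron trifluoride assisted variant for weak acceptors, and copper-catalysed Grignard additions that create quaternary carbons on β,β-disubstituted enones; their combination on a 2-alkylchromone is untested. No ring is closed, since arene and pyranone are both present in the planar acceptor. C2 is set by the chiral diphosphine on copper, which must distinguish the two enantiotopic faces of the flat cation; the C4' and C8' centres of the chain lie too far from the reacting carbon to interfere, so the outcome should be under catalyst control. The step needs 1,4- over 1,2-addition and C–C bond formation over deprotonation of the acidic 2-methyl group: the peri methyl on C5 shields C4, the soft copper alkyl prefers C2, and slow addition at −78 °C keeps the concentration of free Grignard reagent low. The distant 1,1-disubstituted alkene and the aryl silyl ether are inert under these cold aprotic conditions, and the acidic, base-free work-up avoids retro-oxa-Michael opening that would scramble C2.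

Step 16
Reactants: 24 (R)-6-(tert-butyldimethylsilyloxy)-2,5,7,8-tetramethyl-2-[(4R,8S)-4,8,12-trimethyltridec-12-enyl]chroman-4-one
Product: 25 (2R)-6-(tert-butyldimethylsilyloxy)-2,5,7,8-tetramethyl-2-[(4R,8S)-4,8,12-trimethyltridec-12-enyl]chroman-4-ol (both C4 epimers)
Conditions: NaBH4, CeCl3·7H2O, MeOH/THF, 0 °C
Reagents that add atoms: none
Why: Luche reduction gives fast 1,2-hydride delivery in a nearly neutral medium, so the ketone is not left under base where ring opening could epimerise C2; the new C4 centre is not controlled and is erased in step 17.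

Step 17
Reactants: 25 (2R)-6-(tert-butyldimethylsilyloxy)-2,5,7,8-tetramethyl-2-[(4R,8S)-4,8,12-trimethyltridec-12-enyl]chroman-4-ol
Product: 26 tert-butyldimethyl{(R)-2,5,7,8-tetramethyl-2-[(4R,8S)-4,8,12-trimethyltridec-12-enyl]chroman-6-yloxy}silane
Conditions: Et3SiH (5 equiv), BF3·OEt2 (1.5 equiv), CH2Cl2, −78 °C; Et3N, then aq. NaHCO3 at −78 °C
Reagents that add atoms: none
Why: Ionic deoxygenation, in which the Lewis acid ionises the benzylic C4–O bond with help from the ring oxygen O1 ortho to C4a and the silane delivers hydride, should proceed at −78 °C without a protic acid strong enough to protonate the 1,1-disubstituted alkene.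

Step 18
Reactants: 26 tert-butyldimethyl{(R)-2,5,7,8-tetramethyl-2-[(4R,8S)-4,8,12-trimethyltridec-12-enyl]chroman-6-yloxy}silane
Product: 27 (R)-2,5,7,8-tetramethyl-2-[(4R,8S)-4,8,12-trimethyltridec-12-enyl]chroman-6-ol (target, CNP0115007.1)
Conditions: Bu4NF, THF, 0 °C, argon; then AcOH
Reagents that add atoms: none
Why: Fluoride cleaves the aryl silyl ether under conditions that affect neither the alkene nor any stereocentre, and the acidic quench under argon protects the air-sensitive phenoxide.

**Compound list**
1 | trimethylhydroquinone (2,3,5-trimethylbenzene-1,4-diol) | Cc1cc(O)c(C)c(C)c1O | starting material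
2 | 1-(2,5-dihydroxy-3,4,6-trimethylphenyl)ethanone | CC(=O)c1c(C)c(O)c(C)c(C)c1O | intermediate
3 | 1-(2,5-dihydroxy-3,4,6-trimethylphenyl)butane-1,3-dione | CC(=O)CC(=O)c1c(C)c(O)c(C)c(C)c1O | intermediate
4 | 6-hydroxy-2,5,7,8-tetramethyl-4H-chromen-4-one | CC1=CC(=O)c2c(C)c(O)c(C)c(C)c2O1 | intermediate
5 | 6-(tert-butyldimethylsilyloxy)-2,5,7,8-tetramethyl-4H-chromen-4-one | CC1=CC(=O)c2c(C)c(O[Si](C)(C)C(C)(C)C)c(C)c(C)c2O1 | intermediate
6 | (S)-3-bromo-2-methylpropan-1-ol | BrC[C@@H](C)CO | starting material
7 | (S)-(3-bromo-2-methylpropoxy)(tert-butyl)dimethylsilane | BrC[C@@H](C)CO[Si](C)(C)C(C)(C)C | intermediate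
8 | 4-bromo-2-methylbut-1-ene | C=C(C)CCBr | starting material
9 | 3-methylbut-3-enylmagnesium bromide | C=C(C)CC[Mg]Br | intermediate
10 | (R)-tert-butyl(2,6-dimethylhept-6-enyloxy)dimethylsilane | C=C(C)CCC[C@@H](C)CO[Si](C)(C)C(C)(C)C | intermediate
11 | (R)-2,6-dimethylhept-6-en-1-ol | C=C(C)CCC[C@@H](C)CO | intermediate
12 | (R)-7-bromo-2,6-dimethylhept-1-ene | C=C(C)CCC[C@@H](C)CBr | intermediate
13 | (S)-citronellyl bromide ((S)-8-bromo-2,6-dimethyloct-2-ene) | CC(C)=CCC[C@H](C)CCBr | starting material
14 | (S)-6-bromo-4-methylhexanal | O=CCC[C@H](C)CCBr | intermediate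
15 | (S)-6-bromo-4-methylhexan-1-ol | OCCC[C@H](C)CCBr | intermediate
16 | (S)-(6-bromo-4-methylhexyloxy)(tert-butyl)dimethylsilane | CC(C)(C)[Si](C)(C)OCCC[C@H](C)CCBr | intermediate
17 | (R)-2,6-dimethylhept-6-enylmagnesium bromide | C=C(C)CCC[C@@H](C)C[Mg]Br | intermediate
18 | tert-butyldimethyl[(4R,8S)-4,8,12-trimethyltridec-12-enyloxy]silane | C=C(C)CCC[C@@H](C)CCC[C@@H](C)CCCO[Si](C)(C)C(C)(C)C | intermediate
19 | (4R,8S)-4,8,12-trimethyltridec-12-en-1-ol | C=C(C)CCC[C@@H](C)CCC[C@@H](C)CCCO | intermediate
20 | (6S,10R)-13-bromo-2,6,10-trimethyltridec-1-ene | C=C(C)CCC[C@@H](C)CCC[C@@H](C)CCCBr | intermediate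
21 | (4R,8S)-4,8,12-trimethyltridec-12-enylmagnesium bromide | C=C(C)CCC[C@@H](C)CCC[C@@H](C)CCC[Mg]Br | intermediate
22 | 6-(tert-butyldimethylsilyloxy)-2,5,7,8-tetramethyl-4-(trimethylsilyloxy)chromenylium trifluoromethanesulfonate | Cc1cc(O[Si](C)(C)C)c2c(C)c(O[Si](C)(C)C(C)(C)C)c(C)c(C)c2[o+]1.[O-]S(=O)(=O)C(F)(F)F | intermediate
23 | (R)-6-(tert-butyldimethylsilyloxy)-2,5,7,8-tetramethyl-2-[(4R,8S)-4,8,12-trimethyltridec-12-enyl]-4-(trimethylsilyloxy)-2H-chromene | C=C(C)CCC[C@@H](C)CCC[C@@H](C)CCC[C@]1(C)C=C(O[Si](C)(C)C)c2c(C)c(O[Si](C)(C)C(C)(C)C)c(C)c(C)c2O1 | intermediate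
24 | (R)-6-(tert-butyldimethylsilyloxy)-2,5,7,8-tetramethyl-2-[(4R,8S)-4,8,12-trimethyltridec-12-enyl]chroman-4-one | C=C(C)CCC[C@@H](C)CCC[C@@H](C)CCC[C@]1(C)CC(=O)c2c(C)c(O[Si](C)(C)C(C)(C)C)c(C)c(C)c2O1 | intermediate
25 | (2R)-6-(tert-butyldimethylsilyloxy)-2,5,7,8-tetramethyl-2-[(4R,8S)-4,8,12-trimethyltridec-12-enyl]chroman-4-ol, both C4 epimers | C=C(C)CCC[C@@H](C)CCC[C@@H](C)CCC[C@]1(C)CC(O)c2c(C)c(O[Si](C)(C)C(C)(C)C)c(C)c(C)c2O1 | intermediate
26 | tert-butyldimethyl{(R)-2,5,7,8-tetramethyl-2-[(4R,8S)-4,8,12-trimethyltridec-12-enyl]chroman-6-yloxy}silane | C=C(C)CCC[C@@H](C)CCC[C@@H](C)CCC[C@]1(C)CCc2c(C)c(O[Si](C)(C)C(C)(C)C)c(C)c(C)c2O1 | intermediate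
27 | (R)-2,5,7,8-tetramethyl-2-[(4R,8S)-4,8,12-trimethyltridec-12-enyl]chroman-6-ol | C=C(C)CCC[C@@H](C)CCC[C@@H](C)CCC[C@]1(C)CCc2c(C)c(O)c(C)c(C)c2O1 | target

**Step count**
Total: 18 steps. Longest linear sequence: 12 steps (5, 6, 7, 8, 11, 12, 13, 14, 15, 16, 17, 18).

**Steps most likely to fail**

1. Step 15 (proposed new method). The donor-substituted, already methylated C2 may resist attack, so that deprotonation of the 2-methyl group or 1,2-addition takes over. Face discrimination by the ligand may be poor, or C2 may be scrambled by ring opening during work-up. The fallback uses known chemistry, sets out from 21 and 2, and returns to the route at 24. Grignard reagent 21 is acylated with N-methoxy-N-methylacetamide (THF, 0 °C) to give (6R,10S)-6,10,14-trimethylpentadec-14-en-2-one F1. Kabbe condensation of F1 with acetophenone 2 (pyrrolidine, EtOH/toluene, reflux) builds the pyranone by aldol condensation and oxa-Michael closure. It gives 6-hydroxy-2,5,7,8-tetramethyl-2-[(4R,8S)-4,8,12-trimethyltridec-12-enyl]chroman-4-one F2 as both C2 epimers, without control at C2. Silylation (TBSCl, imidazole, DMF) gives the silyl ether as the epimer mixture F3. Preparative HPLC on a cellulose carbamate chiral stationary phase should deliver 24. The (2S) epimer F4 is re-equilibrated under the Kabbe conditions and recycled.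

2. Step 17. The Lewis acid or adventitious protic acid may isomerise or ionically hydrogenate the 1,1-disubstituted alkene. Elimination to the 2H-chromene or ionisation of the C2–O1 bond may compete with hydride capture. The fallback sets out from 25 and returns at 26. Alcohol 25 is acylated with O-phenyl chlorothionoformate (pyridine, 4-dimethylaminopyridine, CH2Cl2) to give the O-phenyl thionocarbonate of 25 F5. Barton–McCombie radical deoxygenation (Bu3SnH, AIBN, toluene, 90 °C) then gives 26 under neutral conditions to which the isolated alkene is inert.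

3. Step 2. The electron-rich hydroquinone polyanion may be oxidised by traces of air, and the Claisen condensation on the hindered, doubly flanked acetyl group may stall. The fallback sets out from 2 and returns at 5, bypassing 3 and 4. Acetophenone 2 is silylated selectively at the unchelated hydroxyl (TBSCl, imidazole, DMF) to give 1-[5-(tert-butyldimethylsilyloxy)-2-hydroxy-3,4,6-trimethylphenyl]ethanone F6. Heating F6 with N,N-dimethylacetamide dimethyl acetal (toluene, 100 °C) gives the enaminone (E)-1-[5-(tert-butyldimethylsilyloxy)-2-hydroxy-3,4,6-trimethylphenyl]-3-(dimethylamino)but-2-en-1-one F7. Acetic acid at rt then closes the pyranone by addition–elimination of the phenol with loss of dimethylamine to give 5.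

**Further compounds**
F1 | step 15 | (6R,10S)-6,10,14-trimethylpentadec-14-en-2-one | C=C(C)CCC[C@@H](C)CCC[C@@H](C)CCCC(C)=O
F2 | step 15 | 6-hydroxy-2,5,7,8-tetramethyl-2-[(4R,8S)-4,8,12-trimethyltridec-12-enyl]chroman-4-one, both C2 epimers | C=C(C)CCC[C@@H](C)CCC[C@@H](C)CCCC1(C)CC(=O)c2c(C)c(O)c(C)c(C)c2O1
F3 | step 15 | 6-(tert-butyldimethylsilyloxy)-2,5,7,8-tetramethyl-2-[(4R,8S)-4,8,12-trimethyltridec-12-enyl]chroman-4-one, both C2 epimers | C=C(C)CCC[C@@H](C)CCC[C@@H](C)CCCC1(C)CC(=O)c2c(C)c(O[Si](C)(C)C(C)(C)C)c(C)c(C)c2O1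
F4 | step 15 | (S)-6-(tert-butyldimethylsilyloxy)-2,5,7,8-tetramethyl-2-[(4R,8S)-4,8,12-trimethyltridec-12-enyl]chroman-4-one | C=C(C)CCC[C@@H](C)CCC[C@@H](C)CCC[C@@]1(C)CC(=O)c2c(C)c(O[Si](C)(C)C(C)(C)C)c(C)c(C)c2O1
F5 | step 17 | O-{(2R)-6-(tert-butyldimethylsilyloxy)-2,5,7,8-tetramethyl-2-[(4R,8S)-4,8,12-trimethyltridec-12-enyl]chroman-4-yl} O-phenyl thiocarbonate | C=C(C)CCC[C@@H](C)CCC[C@@H](C)CCC[C@]1(C)CC(OC(=S)Oc3ccccc3)c2c(C)c(O[Si](C)(C)C(C)(C)C)c(C)c(C)c2O1
F6 | step 2 | 1-[5-(tert-butyldimethylsilyloxy)-2-hydroxy-3,4,6-trimethylphenyl]ethanone | CC(=O)c1c(C)c(O[Si](C)(C)C(C)(C)C)c(C)c(C)c1O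
F7 | step 2 | (E)-1-[5-(tert-butyldimethylsilyloxy)-2-hydroxy-3,4,6-trimethylphenyl]-3-(dimethylamino)but-2-en-1-one | CN(C)/C(C)=C/C(=O)c1c(C)c(O[Si](C)(C)C(C)(C)C)c(C)c(C)c1O
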